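**Strategy.** The cyclohexane (C1 bears the acrylic acid, C2 OH, C3 the hydroxypropenyl group, C4 methyl and vinyl, C5 is CH2, C6 the acyloxy group) is assembled from a C2–C3–C4 lactone and a C5–C6–C1 triflate in one flask. Enolate alkylation forms C4–C5, then an indium Barbier allylation forms C1–C2. The step exploits that the C4 vinyl carbon and the C3 CH2OH are trans on the ring: a temporary δ-lactone ties them, steers the alkylation at C4 anti to the future C2 carbon and locks the chair in which indium holds the syn-axial C6 and C2 oxygens. The lactone later becomes vinyl and CH2OH.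

Key step: step 11

Assumption: the free cis-γ-hydroxy acid 27 is taken to be kinetically stable towards lactonization during a cold, buffered (pH about 5) isolation.

Ring numbering used throughout: that of the target name (C1 carries the propenoic acid, C4 is quaternary).

Step 1
Reactants: 1 1,2:5,6-di-O-isopropylidene-D-mannitol
Product: 2 (4R)-2,2-dimethyl-1,3-dioxolane-4-carbaldehyde
Conditions: NaIO4, CH2Cl2/aq. NaHCO3, rt
Reagents that add atoms: none
Why: Periodate glycol cleavage of the central diol should give two equivalents of the aldehyde, whose stereocentre comes unchanged from D-mannitol.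

Step 2
Reactants: 2 (4R)-2,2-dimethyl-1,3-dioxolane-4-carbaldehyde; 3 tert-butyl prop-2-enoate
Product: 4 tert-butyl 2-{[(4R)-2,2-dimethyl-1,3-dioxolan-4-yl](hydroxy)methyl}prop-2-enoate (both carbinol epimers)
Conditions: DABCO (0.5 eq), dioxane/H2O 1:1, rt
Reagents that add atoms: none
Why: Morita–Baylis–Hillman reaction; the new carbinol centre may form as a mixture because it becomes sp2 in step 3.

Step 3
Reactants: 4 tert-butyl 2-{[(4R)-2,2-dimethyl-1,3-dioxolan-4-yl](hydroxy)methyl}prop-2-enoate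
Product: 5 tert-butyl (2Z)-2-(chloromethyl)-3-[(4S)-2,2-dimethyl-1,3-dioxolan-4-yl]prop-2-enoate
Conditions: NCS, Me2S, CH2Cl2, −40 → 0 °C
Reagents that add atoms: N-chlorosuccinimide (O=C1CCC(=O)N1Cl)
Why: Corey–Kim-type activation of the allylic alcohol followed by SN2′ attack of chloride should give the transposed 2-(chloromethyl)enoate as the more stable (Z)-isomer (dioxolanyl trans to the ester), with the dioxolane stereocentre untouched.

Step 4
Reactants: 5 tert-butyl (2Z)-2-(chloromethyl)-3-[(4S)-2,2-dimethyl-1,3-dioxolan-4-yl]prop-2-enoate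
Product: 6 tert-butyl (2Z,4S)-2-(chloromethyl)-4,5-dihydroxypent-2-enoate
Conditions: AcOH/H2O 4:1, 40 °C
Reagents that add atoms: none
Why: Acid-catalysed acetonide hydrolysis; the C4 hydroxyl is trans to the ester across the double bond, so it cannot lactonize, and the neutral hydroxyl should not displace the chloride under acid.

Step 5
Reactants: 6 tert-butyl (2Z,4S)-2-(chloromethyl)-4,5-dihydroxypent-2-enoate
Product: 7 tert-butyl (2Z,4S)-2-(chloromethyl)-4-[(triethylsilyl)oxy]-5-{[(trifluoromethyl)sulfonyl]oxy}pent-2-enoate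
Conditions: Tf2O, 2,6-lutidine, CH2Cl2, −78 °C; then Et3SiOTf, −78 → −50 °C; used at once
Reagents that add atoms: trifluoromethanesulfonic anhydride (O=S(=O)(OS(=O)(=O)C(F)(F)F)C(F)(F)F); triethylsilyl trifluoromethanesulfonate (CC[Si](CC)(CC)OS(=O)(=O)C(F)(F)F)
Why: Selective O-sulfonylation of the primary hydroxyl at −78 °C followed by in situ O-silylation of the secondary hydroxyl, which should prevent epoxide formation.

Step 6
Reactants: 8 2-bromoprop-2-en-1-ol
Product: 9 [(2-bromoprop-2-en-1-yl)oxy](tert-butyl)dimethylsilane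
Conditions: TBSCl, imidazole, CH2Cl2, 0 °C → rt
Reagents that add atoms: tert-butyldimethylsilyl chloride (CC(C)(C)[Si](C)(C)Cl)
Why: Standard O-silylation of a primary alcohol.

Step 7
Reactants: 9 [(2-bromoprop-2-en-1-yl)oxy](tert-butyl)dimethylsilane
Product: 10 tert-butyl(dimethyl){[2-(4,4,5,5-tetramethyl-1,3,2-dioxaborolan-2-yl)prop-2-en-1-yl]oxy}silane
Conditions: B2pin2, PdCl2(PPh3)2 (3 mol %), PPh3, KOPh, toluene, 50 °C
Reagents that add atoms: bis(pinacolato)diboron (CC1(C)OB(OC1(C)C)B1OC(C)(C)C(C)(C)O1)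
Why: Miyaura borylation of a 1-alkenyl bromide.

Step 8
Reactants: 10 tert-butyl(dimethyl){[2-(4,4,5,5-tetramethyl-1,3,2-dioxaborolan-2-yl)prop-2-en-1-yl]oxy}silane; 11 methyl (2E)-4,4-dimethoxybut-2-enoate
Product: 12 methyl (3R)-4-({[tert-butyl(dimethyl)silyl]oxy}methyl)-3-(dimethoxymethyl)pent-4-enoate
Conditions: [Rh(OH)(cod)]2 (2.5 mol %), (S)-BINAP (5.5 mol %), KOH (cat.), dioxane/H2O 10:1, 50 °C
Reagents that add atoms: none
Why: Hayashi–Miyaura rhodium-catalysed asymmetric 1,4-addition, in which the bisphosphine-bound alkenylrhodium adds to one enantioface of the (E)-enoate and sets C3; (S)-BINAP is chosen on the expectation, by analogy with (E)-crotonates, that it gives the (3R) adduct, and the other antipode is used if the sense proves opposite.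

Step 9
Reactants: 12 methyl (3R)-4-({[tert-butyl(dimethyl)silyl]oxy}methyl)-3-(dimethoxymethyl)pent-4-enoate
Product: 13 (4R)-4-(dimethoxymethyl)-5-methylideneoxan-2-one
Conditions: Bu4NF, THF, 0 °C → rt
Reagents that add atoms: none
Why: Fluoride desilylation followed by lactonization (6-exo-trig transesterification) of the allylic alkoxide onto the methyl ester; the stereocentre is not involved.

Step 10
Reactants: 13 (4R)-4-(dimethoxymethyl)-5-methylideneoxan-2-one
Product: 14 (4R)-4-(dimethoxymethyl)-3-methyl-5-methylideneoxan-2-one (both C3 epimers)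
Conditions: LiN(iPr)2, THF, −78 °C; MeI, −78 → −40 °C
Reagents that add atoms: iodomethane (CI)
Why: Lactone enolate alkylation; the C3 configuration is irrelevant because this centre is enolized again in step 11.

Step 11
Reactants: 14 (4R)-4-(dimethoxymethyl)-3-methyl-5-methylideneoxan-2-one; 7 tert-butyl (2Z,4S)-2-(chloromethyl)-4-[(triethylsilyl)oxy]-5-{[(trifluoromethyl)sulfonyl]oxy}pent-2-enoate
Product: 17 tert-butyl 2-[(4aS,5S,6R,7R,8aR)-5,7-dihydroxy-8a-methyl-4-methylidene-1-oxo-3,4,4a,5,6,7,8,8a-octahydro-1H-isochromen-6-yl]prop-2-enoate, via alkylated lactone 15 (not isolated), via hydroxy aldehyde 16 (not isolated)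
Conditions: LiN(SiMe3)2, THF, −78 °C; 7, −78 → −45 °C; then 1 M aq. HCl, 0 °C → rt; then indium powder, NaI (cat.), rt (one flask)
Reagents that add atoms: water (O)
Why: The lithium enolate of 14 is alkylated by the primary triflate of 7 (SN2; the triflate should react at −78 °C, where the allylic chloride and the hindered enoate do not) to give 15, the new bond entering anti to the neighbouring dimethoxymethyl group, which sets the quaternary centre. Aqueous HCl then unmasks the aldehyde and the secondary alcohol (16), and indium converts the (Z)-2-(chloromethyl)enoate into an allylindium that adds through its γ-carbon to the aldehyde, a Barbier allylation of the kind known for 2-(halomethyl)acrylates in water, including carbocycle-forming cases. This closure is a 6-exo-trig addition to the aldehyde and forms the cyclohexane through a chair locked by the trans-fused δ-lactone; in it the free hydroxyl lies axial beside the CH2–In unit and the aldehyde oxygen axial in a Zimmerman–Traxler array, so both oxygens can bind trivalent indium. The (Z)-allyl geometry and this chelate place the acrylate equatorial and cis to both hydroxyls, which fixes the two new ring stereocentres relative to the three present in 16. The step needs chemoselective C-alkylation at the triflate and rapid capture of the epimerizable β,γ-unsaturated aldehyde, which the low temperature and the in situ intramolecular allylation are meant to secure.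

Step 12
Reactants: 17 tert-butyl 2-[(4aS,5S,6R,7R,8aR)-5,7-dihydroxy-8a-methyl-4-methylidene-1-oxo-3,4,4a,5,6,7,8,8a-octahydro-1H-isochromen-6-yl]prop-2-enoate
Product: 18 tert-butyl 2-[(4aS,5S,6R,7R,8aR)-1,5,7-trihydroxy-8a-methyl-4-methylidene-3,4,4a,5,6,7,8,8a-octahydro-1H-isochromen-6-yl]prop-2-enoate (both C1 epimers)
Conditions: iBu2AlH (3.3 eq), CH2Cl2, −78 °C
Reagents that add atoms: none
Why: Partial hydride reduction of a lactone to the lactol at −78 °C, where the hindered tert-butyl enoate should survive; the hemiacetal centre is lost in step 13.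

Step 13
Reactants: 18 tert-butyl 2-[(4aS,5S,6R,7R,8aR)-1,5,7-trihydroxy-8a-methyl-4-methylidene-3,4,4a,5,6,7,8,8a-octahydro-1H-isochromen-6-yl]prop-2-enoate
Product: 19 tert-butyl 2-[(1R,2S,3R,4S,6R)-4-ethenyl-2,6-dihydroxy-3-(3-hydroxyprop-1-en-2-yl)-4-methylcyclohexyl]prop-2-enoate
Conditions: Ph3PCH3Br (slight excess over base), KN(SiMe3)2, THF, 0 °C; then 18, 0 °C → rt
Reagents that add atoms: methyltriphenylphosphonium bromide (C[P+](c1ccccc1)(c1ccccc1)c1ccccc1.[Br-])
Why: Wittig methylenation of the open hydroxy-aldehyde form of the lactol should give the vinyl group on the quaternary carbon and release the primary allylic alcohol; with no excess base the secondary hydroxyls stay protonated and should not attack the tert-butyl ester.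

Step 14
Reactants: 19 tert-butyl 2-[(1R,2S,3R,4S,6R)-4-ethenyl-2,6-dihydroxy-3-(3-hydroxyprop-1-en-2-yl)-4-methylcyclohexyl]prop-2-enoate
Product: 20 tert-butyl 2-[(1R,2S,3R,4S,6R)-3-(3-{[tert-butyl(dimethyl)silyl]oxy}prop-1-en-2-yl)-4-ethenyl-2,6-dihydroxy-4-methylcyclohexyl]prop-2-enoate
Conditions: TBSCl (1.1 eq), imidazole, CH2Cl2, −10 °C
Reagents that add atoms: tert-butyldimethylsilyl chloride (CC(C)(C)[Si](C)(C)Cl)
Why: Selective O-silylation of the primary hydroxyl over the two hindered secondary ones.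

Step 15
Reactants: 21 3-methylfuran-2(5H)-one
Product: 23 (2Z)-4-(acetyloxy)-2-methylbut-2-enoic acid, via sodium hydroxy enoate 22 (not isolated)
Conditions: NaOH (1.0 eq), H2O, 0 °C → rt; evaporation; Ac2O, pyridine, 0 °C; then H2O, NaHSO4 to pH 3, 0 °C
Reagents that add atoms: sodium hydroxide ([Na+].[OH-]); acetic anhydride (CC(=O)OC(C)=O)
Why: Saponification of the butenolide keeps the ring's cis geometry in the (Z)-hydroxy carboxylate, and O-acetylation before acidification should block relactonization.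

Step 16
Reactants: 20 tert-butyl 2-[(1R,2S,3R,4S,6R)-3-(3-{[tert-butyl(dimethyl)silyl]oxy}prop-1-en-2-yl)-4-ethenyl-2,6-dihydroxy-4-methylcyclohexyl]prop-2-enoate; 23 (2Z)-4-(acetyloxy)-2-methylbut-2-enoic acid
Product: 25 tert-butyl 2-[(1S,2S,3R,4S,6R)-6-{[(2Z)-4-(acetyloxy)-2-methylbut-2-enoyl]oxy}-3-(3-{[tert-butyl(dimethyl)silyl]oxy}prop-1-en-2-yl)-4-ethenyl-2-hydroxy-4-methylcyclohexyl]prop-2-enoate, via mixed anhydride 24 (not isolated)
Conditions: 23, 2,4,6-Cl3C6H2COCl, Et3N, toluene, 0 °C; then 20, DMAP, toluene, 0 °C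
Reagents that add atoms: none
Why: Yamaguchi esterification; the C6 hydroxyl, flanked by the ring CH2, should be acylated in preference to the C2 hydroxyl, which lies between two branched ring carbons, and the low temperature is meant to limit Z/E isomerization of the enoate.

Step 17
Reactants: 25 tert-butyl 2-[(1S,2S,3R,4S,6R)-6-{[(2Z)-4-(acetyloxy)-2-methylbut-2-enoyl]oxy}-3-(3-{[tert-butyl(dimethyl)silyl]oxy}prop-1-en-2-yl)-4-ethenyl-2-hydroxy-4-methylcyclohexyl]prop-2-enoate
Product: 26 tert-butyl 2-[(1S,2S,3R,4S,6R)-6-{[(2Z)-4-(acetyloxy)-2-methylbut-2-enoyl]oxy}-4-ethenyl-2-hydroxy-3-(3-hydroxyprop-1-en-2-yl)-4-methylcyclohexyl]prop-2-enoate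
Conditions: HF·pyridine, pyridine, THF, 0 °C
Reagents that add atoms: none
Why: Buffered fluoride cleavage of the primary silyl ether, under which the acetate, the enoate and the tert-butyl ester should persist.

Step 18
Reactants: 26 tert-butyl 2-[(1S,2S,3R,4S,6R)-6-{[(2Z)-4-(acetyloxy)-2-methylbut-2-enoyl]oxy}-4-ethenyl-2-hydroxy-3-(3-hydroxyprop-1-en-2-yl)-4-methylcyclohexyl]prop-2-enoate
Product: 27 2-[(1S,2S,3R,4S,6R)-6-{[(2Z)-4-(acetyloxy)-2-methylbut-2-enoyl]oxy}-4-ethenyl-2-hydroxy-3-(3-hydroxyprop-1-en-2-yl)-4-methylcyclohexyl]prop-2-enoic acid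
Conditions: Me3SiOTf, 2,6-lutidine, CH2Cl2, 0 °C; then MeOH, aq. citrate buffer pH 5, 0 °C
Reagents that add atoms: none
Why: Silyl triflate-mediated cleavage of the tert-butyl ester (loss of isobutene) under non-protic conditions with the hydroxyls transiently silylated, so that the cis-γ-hydroxy acid is released only in the cold buffered work-up.

**Compound list**

1 | 1,2:5,6-di-O-isopropylidene-D-mannitol | CC1(C)OC[C@@H](O1)[C@@H](O)[C@H](O)[C@H]1COC(C)(C)O1 | starting material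
2 | (4R)-2,2-dimethyl-1,3-dioxolane-4-carbaldehyde | O=C[C@H]1COC(C)(C)O1 | intermediate
3 | tert-butyl prop-2-enoate | C=CC(=O)OC(C)(C)C | starting material
4 | tert-butyl 2-{[(4R)-2,2-dimethyl-1,3-dioxolan-4-yl](hydroxy)methyl}prop-2-enoate (both carbinol epimers) | C=C(C(=O)OC(C)(C)C)C(O)[C@H]1COC(C)(C)O1 | intermediate
5 | tert-butyl (2Z)-2-(chloromethyl)-3-[(4S)-2,2-dimethyl-1,3-dioxolan-4-yl]prop-2-enoate | ClC/C(C(=O)OC(C)(C)C)=C\[C@H]1COC(C)(C)O1 | intermediate
6 | tert-butyl (2Z,4S)-2-(chloromethyl)-4,5-dihydroxypent-2-enoate | ClC/C(C(=O)OC(C)(C)C)=C\[C@H](O)CO | intermediate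
7 | tert-butyl (2Z,4S)-2-(chloromethyl)-4-[(triethylsilyl)oxy]-5-{[(trifluoromethyl)sulfonyl]oxy}pent-2-enoate | ClC/C(C(=O)OC(C)(C)C)=C\[C@H](O[Si](CC)(CC)CC)COS(=O)(=O)C(F)(F)F | intermediate
8 | 2-bromoprop-2-en-1-ol | OCC(Br)=C | starting material
9 | [(2-bromoprop-2-en-1-yl)oxy](tert-butyl)dimethylsilane | C=C(Br)CO[Si](C)(C)C(C)(C)C | intermediate
10 | tert-butyl(dimethyl){[2-(4,4,5,5-tetramethyl-1,3,2-dioxaborolan-2-yl)prop-2-en-1-yl]oxy}silane | C=C(CO[Si](C)(C)C(C)(C)C)B1OC(C)(C)C(C)(C)O1 | intermediate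
11 | methyl (2E)-4,4-dimethoxybut-2-enoate | COC(OC)/C=C/C(=O)OC | starting material
12 | methyl (3R)-4-({[tert-butyl(dimethyl)silyl]oxy}methyl)-3-(dimethoxymethyl)pent-4-enoate | COC(=O)C[C@@H](C(OC)OC)C(=C)CO[Si](C)(C)C(C)(C)C | intermediate
13 | (4R)-4-(dimethoxymethyl)-5-methylideneoxan-2-one | COC(OC)[C@@H]1CC(=O)OCC1=C | intermediate
14 | (4R)-4-(dimethoxymethyl)-3-methyl-5-methylideneoxan-2-one (both C3 epimers) | COC(OC)[C@@H]1C(C)C(=O)OCC1=C | intermediate
15 | tert-butyl (2Z,4R)-2-(chloromethyl)-5-[(3R,4S)-4-(dimethoxymethyl)-3-methyl-5-methylidene-2-oxooxan-3-yl]-4-[(triethylsilyl)oxy]pent-2-enoate | COC(OC)[C@@H]1[C@@](C)(C[C@@H](O[Si](CC)(CC)CC)/C=C(\CCl)C(=O)OC(C)(C)C)C(=O)OCC1=C | intermediate (not isolated)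
16 | tert-butyl (2Z,4R)-2-(chloromethyl)-5-[(3R,4S)-4-formyl-3-methyl-5-methylidene-2-oxooxan-3-yl]-4-hydroxypent-2-enoate | O=C[C@@H]1[C@@](C)(C[C@@H](O)/C=C(\CCl)C(=O)OC(C)(C)C)C(=O)OCC1=C | intermediate (not isolated)
17 | tert-butyl 2-[(4aS,5S,6R,7R,8aR)-5,7-dihydroxy-8a-methyl-4-methylidene-1-oxo-3,4,4a,5,6,7,8,8a-octahydro-1H-isochromen-6-yl]prop-2-enoate | O=C1OCC(=C)[C@@H]2[C@H](O)[C@H](C(=C)C(=O)OC(C)(C)C)[C@H](O)C[C@@]12C | intermediate
18 | tert-butyl 2-[(4aS,5S,6R,7R,8aR)-1,5,7-trihydroxy-8a-methyl-4-methylidene-3,4,4a,5,6,7,8,8a-octahydro-1H-isochromen-6-yl]prop-2-enoate (both C1 epimers) | OC1OCC(=C)[C@@H]2[C@H](O)[C@H](C(=C)C(=O)OC(C)(C)C)[C@H](O)C[C@@]12C | intermediate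
19 | tert-butyl 2-[(1R,2S,3R,4S,6R)-4-ethenyl-2,6-dihydroxy-3-(3-hydroxyprop-1-en-2-yl)-4-methylcyclohexyl]prop-2-enoate | C=C[C@]1(C)C[C@@H](O)[C@@H](C(=C)C(=O)OC(C)(C)C)[C@@H](O)[C@H]1C(=C)CO | intermediate
20 | tert-butyl 2-[(1R,2S,3R,4S,6R)-3-(3-{[tert-butyl(dimethyl)silyl]oxy}prop-1-en-2-yl)-4-ethenyl-2,6-dihydroxy-4-methylcyclohexyl]prop-2-enoate | C=C[C@]1(C)C[C@@H](O)[C@@H](C(=C)C(=O)OC(C)(C)C)[C@@H](O)[C@H]1C(=C)CO[Si](C)(C)C(C)(C)C | intermediate
21 | 3-methylfuran-2(5H)-one | CC1=CCOC1=O | starting material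
22 | sodium (2Z)-4-hydroxy-2-methylbut-2-enoate | OC/C=C(/C)C(=O)[O-].[Na+] | intermediate (not isolated)
23 | (2Z)-4-(acetyloxy)-2-methylbut-2-enoic acid | CC(=O)OC/C=C(/C)C(=O)O | intermediate
24 | (2Z)-4-(acetyloxy)-2-methylbut-2-enoic 2,4,6-trichlorobenzoic anhydride | CC(=O)OC/C=C(/C)C(=O)OC(=O)c1c(Cl)cc(Cl)cc1Cl | intermediate (not isolated)
25 | tert-butyl 2-[(1S,2S,3R,4S,6R)-6-{[(2Z)-4-(acetyloxy)-2-methylbut-2-enoyl]oxy}-3-(3-{[tert-butyl(dimethyl)silyl]oxy}prop-1-en-2-yl)-4-ethenyl-2-hydroxy-4-methylcyclohexyl]prop-2-enoate | C=C[C@]1(C)C[C@@H](OC(=O)/C(C)=C\COC(C)=O)[C@@H](C(=C)C(=O)OC(C)(C)C)[C@@H](O)[C@H]1C(=C)CO[Si](C)(C)C(C)(C)C | intermediate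
26 | tert-butyl 2-[(1S,2S,3R,4S,6R)-6-{[(2Z)-4-(acetyloxy)-2-methylbut-2-enoyl]oxy}-4-ethenyl-2-hydroxy-3-(3-hydroxyprop-1-en-2-yl)-4-methylcyclohexyl]prop-2-enoate | C=C[C@]1(C)C[C@@H](OC(=O)/C(C)=C\COC(C)=O)[C@@H](C(=C)C(=O)OC(C)(C)C)[C@@H](O)[C@H]1C(=C)CO | intermediate
27 | 2-[(1S,2S,3R,4S,6R)-6-{[(2Z)-4-(acetyloxy)-2-methylbut-2-enoyl]oxy}-4-ethenyl-2-hydroxy-3-(3-hydroxyprop-1-en-2-yl)-4-methylcyclohexyl]prop-2-enoic acid | C=C[C@]1(C)C[C@@H](OC(=O)/C(C)=C\COC(C)=O)[C@@H](C(=C)C(=O)O)[C@@H](O)[C@H]1C(=C)CO | target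

**Count and risks**

Total step count: 18. Longest linear sequence: 12 steps (steps 6–14 and 16–18, or equally steps 1–5, 11–14 and 16–18).

Steps most likely to fail:

Step 11. The enolate may attack the allylic chloride instead of the triflate; the unmasked aldehyde may epimerize or the hydroxy lactone may translactonize before ring closure; the closure may take the wrong facial course. Fallback: set out from 5. Bu3SnLi/CuBr·SMe2 (THF, −78 °C) replaces chloride by tin to give tert-butyl (2Z)-3-[(4S)-2,2-dimethyl-1,3-dioxolan-4-yl]-2-[(tributylstannyl)methyl]prop-2-enoate F1. Acetonide hydrolysis (AcOH/H2O) gives tert-butyl (2Z,4S)-4,5-dihydroxy-2-[(tributylstannyl)methyl]pent-2-enoate F2. Tf2O/2,6-lutidine then Et3SiOTf gives tert-butyl (2Z,4S)-2-[(tributylstannyl)methyl]-4-[(triethylsilyl)oxy]-5-{[(trifluoromethyl)sulfonyl]oxy}pent-2-enoate F3. Alkylation of the lithium enolate of 14 with F3 gives, after isolation, tert-butyl (2Z,4R)-5-[(3R,4S)-4-(dimethoxymethyl)-3-methyl-5-methylidene-2-oxooxan-3-yl]-2-[(tributylstannyl)methyl]-4-[(triethylsilyl)oxy]pent-2-enoate F4. InCl3 in MeCN/H2O then hydrolyses acetal and silyl ether to tert-butyl (2Z,4R)-5-[(3R,4S)-4-formyl-3-methyl-5-methylidene-2-oxooxan-3-yl]-4-hydroxy-2-[(tributylstannyl)methyl]pent-2-enoate F5 and transmetalates tin to trivalent indium; the allylindium dichloride closes the ring to 17, where the route is rejoined.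

Step 16. Site selection between the two secondary hydroxyls may be poor, and the (Z)-enoate may isomerize during activation. Fallback: set out from 19. 1,3-Dichloro-1,1,3,3-tetraisopropyldisiloxane/imidazole (DMF) reacts first at the primary hydroxyl and then bridges to the nearby C2 hydroxyl, giving tert-butyl 2-[(1R,2S,3R,4S,6R)-4-ethenyl-6-hydroxy-4-methyl-2-oxy-3-(3-oxyprop-1-en-2-yl)cyclohexyl]prop-2-enoate with the two oxygens joined by a 1,1,3,3-tetra(propan-2-yl)disiloxane-1,3-diyl bridge F6. Only the C6 hydroxyl is then free; Yamaguchi esterification with 23 gives the corresponding C6 ester F7, and HF·pyridine removes the disiloxane to return to 26.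

Step 8. The alkenylrhodium intermediate may lose the allylic silyloxy group by β-oxygen elimination, the α-branched alkenylboronate may add slowly, or enantioface selection may be insufficient. Fallback: set out from 11. LiOH hydrolysis gives (2E)-4,4-dimethoxybut-2-enoic acid F8. Pivaloyl chloride/Et3N, then lithiated (4S)-4-benzyl-1,3-oxazolidin-2-one, gives (4S)-4-benzyl-3-[(2E)-4,4-dimethoxybut-2-enoyl]-1,3-oxazolidin-2-one F9. The alkenylcopper reagent prepared from 9 (t-BuLi, then CuBr·SMe2, −78 °C) adds to the chelated s-cis imide anti to the benzyl group to give (4S)-4-benzyl-3-[(3R)-4-({[tert-butyl(dimethyl)silyl]oxy}methyl)-3-(dimethoxymethyl)pent-4-enoyl]-1,3-oxazolidin-2-one F10. Bu4NF then desilylates and the alkoxide expels the auxiliary, which returns to 13.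

Further compounds

F1 | step 11 | tert-butyl (2Z)-3-[(4S)-2,2-dimethyl-1,3-dioxolan-4-yl]-2-[(tributylstannyl)methyl]prop-2-enoate | CCCC[Sn](CCCC)(CCCC)C/C(C(=O)OC(C)(C)C)=C\[C@H]1COC(C)(C)O1
F2 | step 11 | tert-butyl (2Z,4S)-4,5-dihydroxy-2-[(tributylstannyl)methyl]pent-2-enoate | CCCC[Sn](CCCC)(CCCC)C/C(C(=O)OC(C)(C)C)=C\[C@H](O)CO
F3 | step 11 | tert-butyl (2Z,4S)-2-[(tributylstannyl)methyl]-4-[(triethylsilyl)oxy]-5-{[(trifluoromethyl)sulfonyl]oxy}pent-2-enoate | CCCC[Sn](CCCC)(CCCC)C/C(C(=O)OC(C)(C)C)=C\[C@H](O[Si](CC)(CC)CC)COS(=O)(=O)C(F)(F)F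
F4 | step 11 | tert-butyl (2Z,4R)-5-[(3R,4S)-4-(dimethoxymethyl)-3-methyl-5-methylidene-2-oxooxan-3-yl]-2-[(tributylstannyl)methyl]-4-[(triethylsilyl)oxy]pent-2-enoate | COC(OC)[C@@H]1[C@@](C)(C[C@@H](O[Si](CC)(CC)CC)/C=C(\C[Sn](CCCC)(CCCC)CCCC)C(=O)OC(C)(C)C)C(=O)OCC1=C
F5 | step 11 | tert-butyl (2Z,4R)-5-[(3R,4S)-4-formyl-3-methyl-5-methylidene-2-oxooxan-3-yl]-4-hydroxy-2-[(tributylstannyl)methyl]pent-2-enoate | O=C[C@@H]1[C@@](C)(C[C@@H](O)/C=C(\C[Sn](CCCC)(CCCC)CCCC)C(=O)OC(C)(C)C)C(=O)OCC1=C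
F6 | step 16 | tert-butyl 2-[(1R,2S,3R,4S,6R)-4-ethenyl-6-hydroxy-4-methyl-2-oxy-3-(3-oxyprop-1-en-2-yl)cyclohexyl]prop-2-enoate, the two oxy groups bridged by 1,1,3,3-tetra(propan-2-yl)disiloxane-1,3-diyl | C=C[C@]1(C)C[C@@H](O)[C@@H](C(=C)C(=O)OC(C)(C)C)[C@H]2O[Si](C(C)C)(C(C)C)O[Si](C(C)C)(C(C)C)OCC(=C)[C@@H]12
F7 | step 16 | the C6 (2Z)-4-(acetyloxy)-2-methylbut-2-enoate ester of F6 | C=C[C@]1(C)C[C@@H](OC(=O)/C(C)=C\COC(C)=O)[C@@H](C(=C)C(=O)OC(C)(C)C)[C@H]2O[Si](C(C)C)(C(C)C)O[Si](C(C)C)(C(C)C)OCC(=C)[C@@H]12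
F8 | step 8 | (2E)-4,4-dimethoxybut-2-enoic acid | COC(OC)/C=C/C(=O)O
F9 | step 8 | (4S)-4-benzyl-3-[(2E)-4,4-dimethoxybut-2-enoyl]-1,3-oxazolidin-2-one | COC(OC)/C=C/C(=O)N1[C@@H](Cc2ccccc2)COC1=O
F10 | step 8 | (4S)-4-benzyl-3-[(3R)-4-({[tert-butyl(dimethyl)silyl]oxy}methyl)-3-(dimethoxymethyl)pent-4-enoyl]-1,3-oxazolidin-2-one | COC(OC)[C@H](CC(=O)N1[C@@H](Cc2ccccc2)COC1=O)C(=C)CO[Si](C)(C)C(C)(C)C
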